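## Structural features

The target is a germacranolide-type sesquiterpenoid. Its ten-membered carbocycle (C1–C10, with C14 on C10 and the methyl C15 on C4) is fused across C6–C7 to an α,β-unsaturated γ-lactone (C7=C11–C12(=O)–O–C6), and the α-carbon C11 carries the acetoxymethyl group C13. The ring holds a Z trisubstituted olefin C1=C10, a trans-disubstituted epoxide at C2–C3 and a cis (Z-derived) trisubstituted epoxide at C4–C5. C2, C3, C4, C5 and C6 therefore form one unbroken row of stereocentres, and C8 and C9 a second pair on the other flank of the butenolide. Five acyl groups are present (acetates on O8 and O13, an (S)-2-methyloxirane-2-carboxylate on O9, a 3-methylbut-2-enoate on O14, and the lactone), so strong base, nucleophiles and acyl-transfer conditions are excluded late on; both ring epoxides are allylic and acid-labile, and the butenolide has an acidic γ-hydrogen at C6. The real difficulty is threefold: obtaining a ten-membered ring with two Z two-carbon units, setting seven ring stereocentres without the conformational order of a small ring, and telling eight oxygen atoms apart. The feature that answers the first two is that C4 and C9 face each other 1,6 across the ring: a C4–C9 bond turns the cyclodecane into a cis-decalin (ring A: C4–C5–C6–C7–C8–C9; ring B: C4–C3–C2–C1–C10–C9). In that decalin C1=C10 is a cyclohexene and C2, C3, C6 and C8 are ordinary cyclohexane stereocentres. The C9 hydroxyl with a C5 sulfonate is a 1,3-diol monosulfonate whose fragmentation cuts C4–C9 and fixes the C4=C5 geometry from the ring fusion.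

## Logic of the disconnections

**49 ⇒ 48 ⇒ 47.** Cut: the two acetyl C–O bonds (O8, O13), replaced by 4-methoxybenzyl ethers. Reason: an acetate on O13 beside a free O12, or on O8 beside O9, would migrate in any basic step. Gain: both positions travel as one robust ether class that is removed oxidatively. Demand: unmasking and acylation must spare two allylic epoxides and four esters.

**47 ⇒ 46.** Cut: both C–O bonds of the C4–C5 epoxide. Reason: once the lactone exists, C7=C11 is an electron-poor butenolide olefin and C1=C10 carries three allylic C–O bonds, so C4=C5 is the most nucleophilic olefin left. Epoxidation directed by a free O6 hydroxyl before lactonisation would instead risk the tetrasubstituted C7=C11. Gain: two stereocentres fewer. Demand: attack on the outer face of the Z olefin.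

**46 ⇒ 44.** Cut: the O6–C12 acyl bond and the C12 oxidation level. Reason: a butenolide survives neither the base of the fragmentation nor fluoride. Gain: O6 and O12 become a silylated cis-enediol. Demand: O12 must already stand cis to C6 across C7=C11, and no other primary alcohol may be free.

**44 ⇒ 43 ⇒ 42 ⇒ 41 ⇒ 40.** Cut: the O–C3 bond of the C2–C3 epoxide (closed by O2 on a C3 sulfonate with inversion) and the O14 acyl bond. Reason: a trans epoxide cannot exist in six-membered ring B and must be closed after the ring is opened, whereas its cis-2,3-diol precursor can be made in ring B. Gain: C2/C3 become a protected cis-diol. Demand: O3 and O14 must be unmasked before O2, O6 and O12; hence triethylsilyl on O3/O14 and tert-butyldimethylsilyl on the other three. A tert-butyldimethylsilyl ether on O14 could not be told from the one on O12 after fluoride.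

**40 ⇒ 36 + 38; 36 ⇒ 35.** Cut: the O9 acyl bond, then C9–H. Reason: O9 is the only oxygen that leaves the fragmentation unprotected (as the ketone). Gain: 35 has no free hydroxyl. Demand: hydride must give the 8,9-threo alcohol.

**35 ⇒ 33 (key).** Retron: a cyclodec-4-en-9-one is the fragmentation product of a decalin with C9–OH and C5–sulfonate. Reason: both Z olefins and C2, C3, C6, C8 are then set on six-membered rings. Gain: no macrocyclisation. Demand: cis ring fusion, sulfonate trans to the C4 methyl, and no other oxygen able to trigger or accept a fragmentation.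

**33 ⇒ 32 ⇒ 31 ⇒ 30 ⇒ 29 ⇒ 28.** Cut: two O–Si bonds, the O–O reduction, O5–S, C5–H, then the C6–O and C12–O bonds as one peroxide bridge. Reason: a singlet-oxygen cycloadduct delivers O6 and O12 to the same side of C7=C11, which fixes the tetrasubstituted olefin geometry and distinguishes C12 from C13 in one step. Gain: ring A becomes a simple dienone. Demand: oxygen on the α face; the C5 ketone is reduced only after the cycloaddition so that O5 is the only free secondary hydroxyl when the mesylate is made.

**28 ⇒ 22 + 25; 25 ⇒ 23 + 24; 22 ⇒ 20.** Cut: C7–C11. Reason: C7 carries the methoxy group of the quinone, and exchanging it for a triflate makes C7 a cross-coupling electrophile. Gain: the three-carbon unit C11–C13 arrives in one piece. Demand: sulfonylation at O7, not O5.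

**20 ⇒ 19 ⇒ 16 ⇒ 15 ⇒ 14.** Cut: the C2–O bond, with C1=C10 moved back to C1=C2. Reason: the cycloaddition leaves C1=C2 and an oxygen on C3, which directs an epoxide to the same face; selenide opening and selenoxide elimination then move the olefin to C1=C10. Gain: C2 stereochemistry comes from C3. Demand: opening at C1 and syn elimination toward C10.

**14 ⇒ 13 ⇒ 12 ⇒ 11 ⇒ 8.** Cut: both ester groups, the O8 benzyl ether, C8–H and C9–O. Reason: C9–H is the only enolisable hydrogen of 8, and the new C9 hydroxyl then steers hydride to C8 (and later to C5). Gain: back to the primary cycloadduct. Demand: oxygen must enter C9 cis to the C4 methyl.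

**8 ⇒ 6 + 7.** Cut: C3–C4 and C9–C10 (Diels–Alder retron of ring B). Reason: the quinone supplies all six functionalised carbons of ring A and the angular methyl. Gain: two flat components. Demand: reaction at the methyl-bearing double bond, which needs a donor on the other one. The parent 2-methyl-1,4-benzoquinone would react at its unsubstituted double bond and give no angular methyl, so 7 is used. The acyloxy-bearing diene terminus must bond to C4, with endo and facial control.

**6 ⇒ 5 ⇒ 4 ⇒ 1 + 2; 38 ⇒ 37.** Cut: ester C–O bonds only; these are functional-group steps to commercial materials.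

## Other disconnections considered

**Alternative 1:** The cut is C9–C10 together with O–C14. The open-chain aldoxime–allene A1 would be oxidised with PhI(OAc)2 to the nitrile oxide, which adds across the terminal allene double bond to give the isoxazoline-bridged macrocycle A2.
- In its favour: one pericyclic step forms a C–C and a C–O bond, closes the ring and stores the C9 ketone/C14 alcohol pattern in masked form. It is run with both ring epoxides, the lactone and the acetates in place, so the sequence after ring closure would be shorter than in the chosen plan; on that point it is the better plan.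
- Against it: closure of a ten-membered ring must compete with dimerisation of the nitrile oxide. The Z geometry at C1=C10 is created in the cycloaddition and nothing enforces it. The dipole carbon must bond to the central rather than the terminal allene carbon. A1 must be built by acyclic stereocontrol over five contiguous centres.
- Comparison: in the chosen plan both olefin geometries and four stereocentres are fixed by six-membered rings before the large ring exists; in A2 they depend on the conformation of a closing chain. Both routes still have to set C9 by reduction of a ketone (after N–O cleavage of A2); there they are equal. Mechanistically the cycloaddition is as well founded as the fragmentation; its weak point is ring size, not reaction type.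

**Alternative 2:** The cut is C1–C2. The seco glycidic acid–vinyl bromide A3 would lose CO2 under Ir[dF(CF3)ppy]2(dtbbpy)PF6 and blue light, and the oxiranyl radical would be coupled with the Z-vinyl bromide by the nickel catalyst from NiCl2(dme) and 4,4'-di-tert-butyl-2,2'-bipyridine to give the bis-silyl ether A4 of the target core.
- In its favour: it makes the bond next to an epoxide, which polar methods do poorly. Both epoxides and the butenolide are present, and A4 needs only desilylation and two acylations. On step count after the key step it is better than the chosen plan.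
- Against it: an oxiranyl radical inverts easily, so the C2 configuration (the trans epoxide) is not secured by the substrate. Reductive elimination must occur from a strained medium-ring nickelacycle. The Z-vinyl bromide can isomerise by energy transfer. A3 is a fragile α,β-epoxy acid.
- Comparison: the chosen plan sets C2 by a hydroxyl-directed epoxidation on a cyclohexene and never makes a bond at an epoxide carbon. Both plans install the Z C1=C10 unit before the ring event (as a vinyl bromide there, as a cyclohexene here) and are equal on that point. Mechanistically the chosen step is a closed-shell, stereospecific process, while the alternative relies on radical capture whose stereochemical outcome is open.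

**Alternative 3:** The cut is C8–C9. The seco dialdehyde A5 would be coupled by SmI2 (divalent samarium) to the 8,9-syn-diol A6.
- In its favour: one step forms the ring and both carbinol centres. Samarium pinacol closures of medium rings are a known reaction class. A5 can be assembled convergently from two enal halves; in convergence it is better than the chosen linear plan.
- Against it: both aldehydes are enals whose ketyl radical anions have allylic leaving groups (acetate, silyloxy, ester) and can eliminate or couple at the γ-carbon. The sense of the syn-diol relative to C6 rests on the chain conformation. O8 and O9 then emerge as two similar secondary allylic alcohols that must receive different acyl groups.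
- Comparison: the chosen plan never has to distinguish O8 from O9, because O8 is an ether and C9 a ketone when the ring appears; this is its clearest structural advantage. On the stereochemistry at C9 both plans depend on the conformation of a ten-membered ring and are equal. Step economy before the key step favours the alternative; after it, the chosen plan.

Key step: step 21

Conventions: locants are those of the target throughout. In the decalins α means cis to the C4 methyl and β trans to it, judged in the ring that holds the carbon. PMB = 4-methoxybenzyl, TES = triethylsilyl, TBS = tert-butyldimethylsilyl, Ms = methanesulfonyl.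

Assumption: the phenyl group of the (S)-2-methoxy-2-phenylacetyl residue in 6 is taken to shield the diene face that leads to the unwanted series (perpendicular π-shielding model of O-methylmandelate dienyl esters); if the sense proved opposite, the (R)-acid would be used in step 1 with nothing else changed.

## Route

**Step 1**
Reactants: 1 potassium (1E,3E)-5-oxopenta-1,3-dien-1-olate; 2 (S)-2-methoxy-2-phenylacetic acid
Product: 4 (1E,3E)-5-oxopenta-1,3-dien-1-yl (S)-2-methoxy-2-phenylacetate, via acid chloride 3 (not isolated)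
Conditions: 2, (COCl)2, N,N-dimethylformamide (cat.), CH2Cl2, 0 °C, evaporate; then 1, 18-crown-6 (cat.), THF, −20 to 0 °C
Reagents that add atoms: none
Why: O-Acylation of the ambident pentadienolate by the hard acid chloride should give the dienyl ester with the 1E,3E geometry of the salt retained; forming the acid chloride with oxalyl chloride at low temperature should leave the (S) centre intact.

**Step 2**
Reactants: 4 (1E,3E)-5-oxopenta-1,3-dien-1-yl (S)-2-methoxy-2-phenylacetate
Product: 5 (1E,3E)-5-hydroxypenta-1,3-dien-1-yl (S)-2-methoxy-2-phenylacetate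
Conditions: NaBH4, CeCl3·7H2O, MeOH/THF, −78 °C
Reagents that add atoms: none
Why: Luche reduction gives clean 1,2-reduction of the dienal; at −78 °C the enol ester is not attacked.

**Step 3**
Reactants: 5 (1E,3E)-5-hydroxypenta-1,3-dien-1-yl (S)-2-methoxy-2-phenylacetate
Product: 6 (1E,3E)-5-acetoxypenta-1,3-dien-1-yl (S)-2-methoxy-2-phenylacetate
Conditions: Ac2O, pyridine, 4-(dimethylamino)pyridine (cat.), CH2Cl2, 0 °C
Reagents that add atoms: acetic anhydride, CC(=O)OC(C)=O
Why: Acylation of the primary allylic alcohol; the acetate tolerates BF3 and is later removed together with the auxiliary ester.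

**Step 4**
Reactants: 6 (1E,3E)-5-acetoxypenta-1,3-dien-1-yl (S)-2-methoxy-2-phenylacetate; 7 2-methoxy-5-methyl-1,4-benzoquinone
Product: 8 cis-decalin adduct (5,8-dione; 7-methoxy-6-ene; 1-ene; 4α-methyl; 9α-H; 3β-[(S)-2-methoxy-2-phenylacetoxy]; 10β-acetoxymethyl)
Conditions: 7, BF3·OEt2 (1.1 equiv), CH2Cl2, −78 °C; then 6, −78 to −30 °C; chromatography
Reagents that add atoms: none
Why: Lewis-acid-promoted Diels–Alder reaction: BF3 binds the more basic C5 carbonyl (the vinylogous-ester carbonyl), which makes C9 the electrophilic terminus, so the diene end remote from the acyloxy group (C10) bonds to C9 and the acyloxy-bearing end (C3) to the methyl-bearing C4, while the methoxy-substituted double bond is deactivated. Endo approach of the 1E,3E diene puts the C3 acyloxy and C10 acetoxymethyl groups cis to each other and trans to the C4 methyl and C9 hydrogen of the cis fusion. The (S)-ester should bias the diene face, and since the two facial isomers are diastereomers the minor one is removed here.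

**Step 5**
Reactants: 8 cis-decalin adduct
Product: 11 9α-hydroxy-5,8-dione (cis-fused ketol), via silyl dienol ether 9 (not isolated), via 9α-silyloxy ketone 10 (not isolated)
Conditions: Me3SiOTf, Et3N, CH2Cl2, −78 to 0 °C; then dimethyldioxirane, acetone/CH2Cl2, −78 °C; then citric acid, MeOH, 0 °C
Reagents that add atoms: dimethyldioxirane, CC1(C)OO1
Why: Rubottom oxidation: enolisation is possible only toward C9, and dimethyldioxirane epoxidises the electron-rich C8=C9 silyl enol ether in preference to the acyloxy-flanked C1=C2 and the push–pull C6=C7 olefins. Oxygen should enter C9 from the α face, anti to the 10β-acetoxymethyl arm and in the sense that keeps both rings chair-like, so the cis fusion (9α-OH cis to the 4α-methyl) is retained.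

**Step 6**
Reactants: 11 9α-hydroxy-5,8-dione
Product: 12 8β,9α-diol (5-one)
Conditions: Me4NBH(OAc)3, MeCN/AcOH, −30 °C
Reagents that add atoms: none
Why: Saksena–Evans reduction: the 9α-hydroxyl exchanges onto boron and delivers hydride to the α face of the C8 carbonyl, which should give the 8β-alcohol (trans-8,9-diol); the vinylogous-ester carbonyl C5 is too electron-rich to be reduced by this reagent.

**Step 7**
Reactants: 12 8β,9α-diol (5-one)
Product: 13 8β-(4-methoxybenzyl) ether
Conditions: 2-(4-methoxybenzyloxy)-4-methylquinoline, MeOTf, MgO, PhCF3, 0 °C to rt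
Reagents that add atoms: 2-(4-methoxybenzyloxy)-4-methylquinoline, COc1ccc(COc2cc(C)c3ccccc3n2)cc1
Why: Ether formation by neutral benzyl transfer from the N-methylquinolinium salt formed in the flask; this avoids acid, which would ionise the C8 alcohol next to the enol ether, and alkoxide base, which would start acyl migration or retro-aldol cleavage. The secondary C8 hydroxyl reacts; the tertiary C9 hydroxyl should not.

**Step 8**
Reactants: 13 8β-(4-methoxybenzyl) ether
Product: 14 3β,14-diol
Conditions: K2CO3 (0.2 equiv), MeOH, 0 °C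
Reagents that add atoms: none
Why: Transesterification: catalytic methoxide removes the activated α-alkoxy ester on O3 and the primary acetate on O14. C4 and C9 carry no hydrogen, so nothing can epimerise, and the low temperature and the poor electron-sink character of the vinylogous-ester carbonyl should hold back retro-aldol cleavage of the new β-hydroxy ketone relationship.

**Step 9**
Reactants: 14 3β,14-diol
Product: 15 1β,2β-epoxide
Conditions: VO(acac)2 (cat.), t-BuOOH, CH2Cl2, 0 °C to rt
Reagents that add atoms: tert-butyl hydroperoxide, CC(C)(C)OO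
Why: Hydroxyl-directed epoxidation: the 3β-allylic and 14-homoallylic hydroxyls bind vanadium and deliver oxygen to the β face of C1=C2, syn to the C3 hydroxyl as is the rule for cyclohex-2-enols; the electron-poor C6=C7 olefin does not react.

**Step 10**
Reactants: 15 1β,2β-epoxide
Product: 16 3,14-bis(triethylsilyl) ether
Conditions: Et3SiCl, imidazole, 4-(dimethylamino)pyridine (cat.), DMF, 0 °C to rt
Reagents that add atoms: chlorotriethylsilane, CC[Si](Cl)(CC)CC
Why: Silylation of the primary and the hindered secondary hydroxyl; the tertiary C9 hydroxyl is not silylated by the chloride.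

**Step 11**
Reactants: 16 3,14-bis(triethylsilyl) ether
Product: 19 2β-hydroxy-1(10)-ene (ring B allylic alcohol), via 1α-phenylselanyl alcohol 17 (not isolated), via selenoxide 18 (not isolated)
Conditions: (PhSe)2, NaBH4, EtOH, 0 to 50 °C; then 30% H2O2, pyridine, THF, 0 °C to rt
Reagents that add atoms: none
Why: Epoxide-to-allylic-alcohol transposition by selenide opening and selenoxide elimination: benzeneselenolate opens the epoxide trans-diaxially at C1, the carbon remote from the C3 silyloxy group, with inversion, leaving O2 on the β face. The selenoxide then eliminates syn with the α-hydrogen on C10 and away from the carbinol carbon, giving C1=C10 and the 2β,3β-cis-diol pattern.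

**Step 12**
Reactants: 19 2β-hydroxy-1(10)-ene
Product: 20 2β-(tert-butyldimethylsilyl) ether
Conditions: t-BuMe2SiOTf (1.2 equiv), 2,6-lutidine, CH2Cl2, −78 °C
Reagents that add atoms: tert-butyldimethylsilyl trifluoromethanesulfonate, CC(C)(C)[Si](C)(C)OS(=O)(=O)C(F)(F)F
Why: Silylation of the only free secondary hydroxyl; at −78 °C the tertiary C9 hydroxyl reacts much more slowly.

**Step 13**
Reactants: 20 2β-(tert-butyldimethylsilyl) ether
Product: 22 5-oxo-6-en-7-yl trifluoromethanesulfonate, via sodium dione enolate 21 (not isolated)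
Conditions: NaSEt (1.05 equiv), DMF, rt; then N-(5-chloropyridin-2-yl)bis(trifluoromethanesulfonimide), −40 to 0 °C
Reagents that add atoms: N-(5-chloropyridin-2-yl)bis(trifluoromethanesulfonimide), FC(F)(F)S(=O)(=O)N(c1ccc(Cl)cn1)S(=O)(=O)C(F)(F)F
Why: Nucleophilic demethylation (SN2 at the methyl of the vinylogous ester by thiolate) gives the 5,7-dione enolate, which is O-sulfonylated; triflation should occur at O7 because O5 is flanked by the quaternary C4. Conjugate addition of thiolate is unproductive because thiolate, not methoxide, is expelled again.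

**Step 14**
Reactants: 23 2,3-dibromoprop-1-ene; 24 (4-methoxyphenyl)methanol
Product: 25 1-{[(2-bromoprop-2-en-1-yl)oxy]methyl}-4-methoxybenzene
Conditions: 24, NaH, THF, 0 °C; then 23, Bu4NI (cat.), rt
Reagents that add atoms: none
Why: Williamson ether synthesis: the alkoxide displaces the allylic bromide; the vinylic bromide is inert to SN2.

**Step 15**
Reactants: 22 5-oxo-6-en-7-yl trifluoromethanesulfonate; 25 1-{[(2-bromoprop-2-en-1-yl)oxy]methyl}-4-methoxybenzene
Product: 28 dienone (7-{3-[(4-methoxybenzyl)oxy]prop-1-en-2-yl}-6-en-5-one), via vinyllithium 26 (not isolated), via vinylzinc chloride 27 (not isolated)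
Conditions: 25, t-BuLi (2 equiv), Et2O, −78 °C; ZnCl2, THF, −78 to 0 °C; then 22, Pd(PPh3)4 (cat.), THF, rt
Reagents that add atoms: none
Why: Negishi coupling: bromine–lithium exchange, transmetalation to zinc and coupling with the electron-poor enol triflate under zerovalent palladium catalysis form C7–C11. The organozinc tolerates the ketone and the tertiary hydroxyl (an extra equivalent allows for protonolysis).

**Step 16**
Reactants: 28 dienone
Product: 29 6α,12-epidioxide (5-one)
Conditions: O2, tetraphenylporphyrin (cat.), visible light, CH2Cl2, −20 °C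
Reagents that add atoms: oxygen, O=O
Why: [4+2] Cycloaddition of singlet oxygen to the s-cis C6=C7–C11=C12 diene: oxygen should add to the α face, away from the 8β-ether and ring B, which places O6 α, and the peroxide bridge forces C12 cis to C6 across the new tetrasubstituted C7=C11. C1=C10 has allylic hydrogens only on oxygen-bearing carbons and should not undergo the ene reaction.

**Step 17**
Reactants: 29 6α,12-epidioxide (5-one)
Product: 30 5β-alcohol
Conditions: Me4NBH(OAc)3, MeCN/AcOH, −30 °C
Reagents that add atoms: none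
Why: Saksena–Evans reduction: the 9α-hydroxyl delivers hydride to the α face of the C5 ketone (1,3-anti reduction of a β-hydroxy ketone), which should give the 5β-alcohol, trans to the C4 methyl as the fragmentation requires; dialkyl peroxides are not reduced by this reagent.

**Step 18**
Reactants: 30 5β-alcohol
Product: 31 5β-methanesulfonate
Conditions: Ms2O, pyridine, 4-(dimethylamino)pyridine (cat.), CH2Cl2, 0 °C
Reagents that add atoms: methanesulfonic anhydride, CS(=O)(=O)OS(C)(=O)=O
Why: Sulfonylation of the only free secondary hydroxyl; pyridine is too weak a base to deprotonate the tertiary C9 hydroxyl (no premature fragmentation) or to isomerise the peroxide.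

**Step 19**
Reactants: 31 5β-methanesulfonate
Product: 32 6α,12-diol 5β-mesylate
Conditions: thiourea, wet MeOH/CH2Cl2, 0 °C to rt
Reagents that add atoms: none
Why: Reduction of the O–O bond by thiourea under neutral conditions unveils the cis-enediol; the hindered secondary mesylate is not displaced.

**Step 20**
Reactants: 32 6α,12-diol 5β-mesylate
Product: 33 fragmentation precursor (6,12-bis-TBS ether; 9α-OH; 5β-OMs)
Conditions: t-BuMe2SiOTf (2.2 equiv), 2,6-lutidine, CH2Cl2, −78 °C
Reagents that add atoms: tert-butyldimethylsilyl trifluoromethanesulfonate, CC(C)(C)[Si](C)(C)OS(=O)(=O)C(F)(F)F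
Why: Silylation of the primary and secondary hydroxyls with a measured amount of triflate; 2,6-lutidine does not ionise the tertiary C9 hydroxyl, which stays free for the next step.

**Step 21**
Reactants: 33 fragmentation precursor
Product: 35 (1(10)Z,4Z)-cyclodeca-1(10),4-dien-9-one, via potassium alkoxide 34 (not isolated)
Conditions: KOtBu (1.1 equiv), THF, −78 to 0 °C; pH 7 phosphate buffer
Reagents that add atoms: none
Why: Grob fragmentation (closest precedent: alkoxide-triggered cleavage of decalin-1,3-diol monosulfonates to cyclodecenones): tert-butoxide deprotonates the only hydroxyl, and in one concerted step the C9–O− lone pair becomes the C9=O π-bond, the C4–C9 σ-electrons become the C4=C5 π-bond and mesylate leaves from C5. No ring is closed by bond formation and no σ-bond of the skeleton is made: the ten-membered ring appears because the bond shared by rings A and B is cut, so two carbocycles become one. No stereocentre is created (C4, C5 and C9 are lost); the stereochemical output is the olefin geometry. The step needs the C5–O bond antiperiplanar to C4–C9, which the 5β-mesylate (trans to the 4α-methyl) has when it is equatorial on the chair of ring A; in that conformer C3 is axial on ring A and gauche to C6, so C3 and C6 end cis on the new double bond (Z), while C1=C10 is Z because it was a cyclohexene. The cis ring fusion is what allows this; a trans-decalin would give the E olefin. In that conformer the leaving group is antiperiplanar to no C–H bond and the C9 oxygen cannot reach the rear of C5, so elimination and oxetane formation should not compete. Other fragmentations are designed out: O3 is silylated (a free or sulfonylated O3 would offer a second 1,3-relationship through C4), O8 is a benzyl-type ether (no 1,2-silyl shift to the alkoxide), and any triethylsilyl shift from O14 to O9 is reversible whereas fragmentation is not. Only a slight excess of base at low temperature and a buffered quench are used because the product has an acidic C8 hydrogen between the ketone and C7=C11.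

**Step 22**
Reactants: 35 (1(10)Z,4Z)-cyclodeca-1(10),4-dien-9-one
Product: 36 (9R)-alcohol
Conditions: NaBH4, CeCl3·7H2O, MeOH/THF, −78 °C
Reagents that add atoms: none
Why: Luche reduction (1,2-selective for the enone); with the C8–O bond antiperiplanar to the incoming hydride (non-chelation model) attack should give the 8,9-threo alcohol (9R), the configuration of the target.

**Step 23**
Reactants: 37 methyl (S)-2-methyloxirane-2-carboxylate
Product: 38 potassium (S)-2-methyloxirane-2-carboxylate
Conditions: KOSiMe3, THF, 0 °C to rt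
Reagents that add atoms: potassium trimethylsilanolate, C[Si](C)(C)[O-].[K+]
Why: Anhydrous ester cleavage by silanolate gives the carboxylate salt directly and avoids the free epoxy acid and aqueous acid; the quaternary epoxide carbon cannot epimerise.

**Step 24**
Reactants: 36 (9R)-alcohol; 38 potassium (S)-2-methyloxirane-2-carboxylate
Product: 40 C9 (S)-2-methyloxirane-2-carboxylate, via mixed anhydride 39 (not isolated)
Conditions: 38, 2,4,6-trichlorobenzoyl chloride, THF, 0 °C; then 36, 4-(dimethylamino)pyridine, toluene, rt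
Reagents that add atoms: none
Why: Yamaguchi esterification: the carboxylate forms the mixed anhydride and the acylpyridinium ion acylates the hindered allylic C9 hydroxyl with retention at C9; the epoxide carbon α to the carbonyl is deactivated toward opening by chloride.

**Step 25**
Reactants: 40 C9 (S)-2-methyloxirane-2-carboxylate
Product: 41 3,14-diol
Conditions: pyridinium 4-toluenesulfonate (cat.), MeOH/CH2Cl2, 0 °C
Reagents that add atoms: none
Why: Acid-catalysed methanolysis discriminates by silyl size: the triethylsilyl ethers on O14 and O3 are cleaved far faster than the tert-butyldimethylsilyl ethers; the epoxy ester is inert to this weak acid.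

**Step 26**
Reactants: 41 3,14-diol
Product: 42 14-(3-methylbut-2-enoate)
Conditions: 3-methylbut-2-enoyl chloride (1.05 equiv), pyridine, CH2Cl2, −40 °C
Reagents that add atoms: 3-methylbut-2-enoyl chloride, CC(C)=CC(Cl)=O
Why: Acylation: the primary allylic O14 hydroxyl reacts far faster than the secondary O3 hydroxyl, which is flanked by the silyloxy-bearing C2 and the trisubstituted C4.

**Step 27**
Reactants: 42 14-(3-methylbut-2-enoate)
Product: 43 3-methanesulfonate
Conditions: MsCl, Et3N, CH2Cl2, −30 °C; used crude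
Reagents that add atoms: methanesulfonyl chloride, CS(Cl)(=O)=O
Why: Sulfonylation (via sulfene) of the one remaining hydroxyl; the allylic mesylate is not purified but taken on at once.

**Step 28**
Reactants: 43 3-methanesulfonate
Product: 44 2,3-epoxide 6,12-diol
Conditions: Bu4NF, THF, 0 °C
Reagents that add atoms: none
Why: Fluoride removes the three silyl groups, and the C2 alkoxide displaces the C3 mesylate from the rear (intramolecular Williamson reaction, inversion at C3, retention at C2); this turns the 2,3-cis pattern into the trans-disubstituted epoxide that a six-membered ring could not have held. No ester has a free hydroxyl on a neighbouring carbon, so acyl migration has no easy path.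

**Step 29**
Reactants: 44 2,3-epoxide 6,12-diol
Product: 46 butenolide, via lactol 45 (not isolated)
Conditions: 2,2,6,6-tetramethylpiperidin-1-oxyl (cat.), PhI(OAc)2, CH2Cl2, rt
Reagents that add atoms: none
Why: Oxidative lactonisation by the oxoammonium salt: the primary allylic C12 alcohol is oxidised to the aldehyde, captured by the cis-disposed O6 as a lactol, and oxidised again to the lactone; O14 is already an ester, so no second primary alcohol competes.

**Step 30**
Reactants: 46 butenolide
Product: 47 4,5-epoxide (bis-PMB ether)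
Conditions: 3-chloroperoxybenzoic acid, NaHCO3, CH2Cl2, 0 °C
Reagents that add atoms: 3-chloroperoxybenzoic acid, OOC(=O)c1cccc(Cl)c1
Why: Prilezhaev epoxidation: C4=C5 is the most electron-rich olefin left (C7=C11 is in the butenolide, C1=C10 carries three allylic C–O bonds, the ester olefin is conjugated). With H6 in the olefin plane (least allylic strain) the outer face of the Z olefin is the one syn to the lactone oxygen, and attack there gives the (4S,5S)-epoxide.

**Step 31**
Reactants: 47 4,5-epoxide (bis-PMB ether)
Product: 48 8,13-diol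
Conditions: DDQ, CH2Cl2/pH 7 buffer, 0 °C to rt
Reagents that add atoms: none
Why: Oxidative cleavage of both 4-methoxybenzyl ethers (hydride abstraction, hydrolysis of the hemiacetal) under conditions neutral enough for the epoxides and esters.

**Step 32**
Reactants: 48 8,13-diol
Product: 49 target (CNP0279449.1)
Conditions: Ac2O, pyridine, 4-(dimethylamino)pyridine (cat.), CH2Cl2, 0 °C
Reagents that add atoms: acetic anhydride, CC(=O)OC(C)=O
Why: Acetylation of the secondary C8 and primary C13 hydroxyls under nucleophilic catalysis completes the target; the short reaction at 0 °C leaves little time for an acyl shift from O9 to O8.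

## Compound list

1 | potassium (1E,3E)-5-oxopenta-1,3-dien-1-olate (glutaconaldehyde potassium salt) | [K+].[O-]/C=C/C=C/C=O | starting material
2 | (S)-2-methoxy-2-phenylacetic acid | CO[C@H](C(=O)O)c1ccccc1 | starting material
3 | (S)-2-methoxy-2-phenylacetyl chloride | CO[C@H](C(=O)Cl)c1ccccc1 | intermediate
4 | (1E,3E)-5-oxopenta-1,3-dien-1-yl (S)-2-methoxy-2-phenylacetate | CO[C@H](C(=O)O/C=C/C=C/C=O)c1ccccc1 | intermediate
5 | (1E,3E)-5-hydroxypenta-1,3-dien-1-yl (S)-2-methoxy-2-phenylacetate | CO[C@H](C(=O)O/C=C/C=C/CO)c1ccccc1 | intermediate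
6 | (1E,3E)-5-acetoxypenta-1,3-dien-1-yl (S)-2-methoxy-2-phenylacetate | CO[C@H](C(=O)O/C=C/C=C/COC(C)=O)c1ccccc1 | intermediate
7 | 2-methoxy-5-methyl-1,4-benzoquinone | COC1=CC(=O)C(C)=CC1=O | starting material
8 | cis-decalin adduct: 5,8-dione, C6=C7 with 7-OMe, C1=C2, 4α-methyl, 9α-H, 3β-[(S)-2-methoxy-2-phenylacetoxy], 10β-CH2OAc | C[C@]12C(=O)C=C(OC)C(=O)[C@H]1[C@@H](COC(C)=O)C=C[C@H]2OC(=O)[C@@H](OC)c1ccccc1 | intermediate
9 | 8-trimethylsilyloxy-6,8(9)-diene (silyl dienol ether of 8) | C[C@]12C(=O)C=C(OC)C(O[Si](C)(C)C)=C1[C@@H](COC(C)=O)C=C[C@H]2OC(=O)[C@@H](OC)c1ccccc1 | intermediate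
10 | 9α-trimethylsilyloxy derivative of 8 | C[C@]12C(=O)C=C(OC)C(=O)[C@@]1(O[Si](C)(C)C)[C@@H](COC(C)=O)C=C[C@H]2OC(=O)[C@@H](OC)c1ccccc1 | intermediate
11 | 9α-hydroxy derivative of 8 (cis-fused ketol) | C[C@]12C(=O)C=C(OC)C(=O)[C@@]1(O)[C@@H](COC(C)=O)C=C[C@H]2OC(=O)[C@@H](OC)c1ccccc1 | intermediate
12 | 8β,9α-diol, 5-one (other groups as in 8) | C[C@]12C(=O)C=C(OC)[C@@H](O)[C@@]1(O)[C@@H](COC(C)=O)C=C[C@H]2OC(=O)[C@@H](OC)c1ccccc1 | intermediate
13 | 8β-OPMB, 9α-OH, 5-one (esters as in 8) | C[C@]12C(=O)C=C(OC)[C@@H](OCc3ccc(OC)cc3)[C@@]1(O)[C@@H](COC(C)=O)C=C[C@H]2OC(=O)[C@@H](OC)c1ccccc1 | intermediate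
14 | 3β,14-diol: 8β-OPMB, 9α-OH, 5-one, 7-OMe, C1=C2 | C[C@]12C(=O)C=C(OC)[C@@H](OCc3ccc(OC)cc3)[C@@]1(O)[C@@H](CO)C=C[C@H]2O | intermediate
15 | 1β,2β-epoxide of 14 (epoxide cis to 3β-OH) | C[C@]12C(=O)C=C(OC)[C@@H](OCc3ccc(OC)cc3)[C@@]1(O)[C@@H](CO)[C@H]3O[C@H]3[C@H]2O | intermediate
16 | 3β,14-bis(triethylsilyl) ether of 15 | C[C@]12C(=O)C=C(OC)[C@@H](OCc3ccc(OC)cc3)[C@@]1(O)[C@@H](CO[Si](CC)(CC)CC)[C@H]3O[C@H]3[C@H]2O[Si](CC)(CC)CC | intermediate
17 | 1α-phenylselanyl-2β-ol (3β-OTES, 14-OTES) | C[C@]12C(=O)C=C(OC)[C@@H](OCc3ccc(OC)cc3)[C@@]1(O)[C@@H](CO[Si](CC)(CC)CC)[C@H]([Se]c3ccccc3)[C@@H](O)[C@H]2O[Si](CC)(CC)CC | intermediate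
18 | selenoxide of 17 (either configuration at selenium) | C[C@]12C(=O)C=C(OC)[C@@H](OCc3ccc(OC)cc3)[C@@]1(O)[C@@H](CO[Si](CC)(CC)CC)[C@H]([Se](=O)c3ccccc3)[C@@H](O)[C@H]2O[Si](CC)(CC)CC | intermediate
19 | ring B allylic alcohol: 2β-OH, C1=C10, 3β-OTES, 14-OTES, 8β-OPMB, 9α-OH, 5-one, 7-OMe | C[C@]12C(=O)C=C(OC)[C@@H](OCc3ccc(OC)cc3)[C@@]1(O)C(CO[Si](CC)(CC)CC)=C[C@@H](O)[C@H]2O[Si](CC)(CC)CC | intermediate
20 | 2β-OTBS ether of 19 | C[C@]12C(=O)C=C(OC)[C@@H](OCc3ccc(OC)cc3)[C@@]1(O)C(CO[Si](CC)(CC)CC)=C[C@@H](O[Si](C)(C)C(C)(C)C)[C@H]2O[Si](CC)(CC)CC | intermediate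
21 | sodium enolate of the 5,7-dione (7-olate) | [Na+].C[C@]12C(=O)C=C([O-])[C@@H](OCc3ccc(OC)cc3)[C@@]1(O)C(CO[Si](CC)(CC)CC)=C[C@@H](O[Si](C)(C)C(C)(C)C)[C@H]2O[Si](CC)(CC)CC | intermediate
22 | 5-oxo-6-en-7-yl trifluoromethanesulfonate (other groups as in 20) | C[C@]12C(=O)C=C(OS(=O)(=O)C(F)(F)F)[C@@H](OCc3ccc(OC)cc3)[C@@]1(O)C(CO[Si](CC)(CC)CC)=C[C@@H](O[Si](C)(C)C(C)(C)C)[C@H]2O[Si](CC)(CC)CC | intermediate
23 | 2,3-dibromoprop-1-ene | C=C(Br)CBr | starting material
24 | (4-methoxyphenyl)methanol | COc1ccc(CO)cc1 | starting material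
25 | 1-{[(2-bromoprop-2-en-1-yl)oxy]methyl}-4-methoxybenzene | C=C(Br)COCc1ccc(OC)cc1 | intermediate
26 | {3-[(4-methoxybenzyl)oxy]prop-1-en-2-yl}lithium | [Li]C(=C)COCc1ccc(OC)cc1 | intermediate
27 | chloro{3-[(4-methoxybenzyl)oxy]prop-1-en-2-yl}zinc | Cl[Zn]C(=C)COCc1ccc(OC)cc1 | intermediate
28 | dienone: 7-{3-[(4-methoxybenzyl)oxy]prop-1-en-2-yl}-6-en-5-one (other groups as in 20) | C[C@]12C(=O)C=C(C(=C)COCc3ccc(OC)cc3)[C@@H](OCc3ccc(OC)cc3)[C@@]1(O)C(CO[Si](CC)(CC)CC)=C[C@@H](O[Si](C)(C)C(C)(C)C)[C@H]2O[Si](CC)(CC)CC | intermediate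
29 | 6α,12-epidioxide (1,2-dioxine O6–O–C12 across C7=C11, C13H2OPMB on C11), 5-one | C[C@]12C(=O)[C@@H]3OOCC(COCc4ccc(OC)cc4)=C3[C@@H](OCc3ccc(OC)cc3)[C@@]1(O)C(CO[Si](CC)(CC)CC)=C[C@@H](O[Si](C)(C)C(C)(C)C)[C@H]2O[Si](CC)(CC)CC | intermediate
30 | 5β-alcohol of 29 | C[C@]12[C@@H](O)[C@@H]3OOCC(COCc4ccc(OC)cc4)=C3[C@@H](OCc3ccc(OC)cc3)[C@@]1(O)C(CO[Si](CC)(CC)CC)=C[C@@H](O[Si](C)(C)C(C)(C)C)[C@H]2O[Si](CC)(CC)CC | intermediate
31 | 5β-methanesulfonate of 30 | C[C@]12[C@@H](OS(C)(=O)=O)[C@@H]3OOCC(COCc4ccc(OC)cc4)=C3[C@@H](OCc3ccc(OC)cc3)[C@@]1(O)C(CO[Si](CC)(CC)CC)=C[C@@H](O[Si](C)(C)C(C)(C)C)[C@H]2O[Si](CC)(CC)CC | intermediate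
32 | 6α,12-diol 5β-mesylate; C7=C11 with C12H2OH cis to C6 and C13H2OPMB cis to C8 | C[C@]12[C@@H](OS(C)(=O)=O)[C@H](O)/C(=C(/COCc3ccc(OC)cc3)CO)[C@@H](OCc3ccc(OC)cc3)[C@@]1(O)C(CO[Si](CC)(CC)CC)=C[C@@H](O[Si](C)(C)C(C)(C)C)[C@H]2O[Si](CC)(CC)CC | intermediate
33 | fragmentation precursor, cis-decalin (2R,3S,4S,5R,6R,8R,9R): 2β-OTBS, 3β-OTES, 4α-Me, 5β-OMs, 6α-OTBS, 8β-OPMB, 9α-OH, 14-OTES, C1=C10, C7=C11(C12H2OTBS cis to C6)(C13H2OPMB) | C[C@]12[C@@H](OS(C)(=O)=O)[C@H](O[Si](C)(C)C(C)(C)C)/C(=C(/COCc3ccc(OC)cc3)CO[Si](C)(C)C(C)(C)C)[C@@H](OCc3ccc(OC)cc3)[C@@]1(O)C(CO[Si](CC)(CC)CC)=C[C@@H](O[Si](C)(C)C(C)(C)C)[C@H]2O[Si](CC)(CC)CC | intermediate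
34 | potassium 9-alkoxide of 33 | [K+].C[C@]12[C@@H](OS(C)(=O)=O)[C@H](O[Si](C)(C)C(C)(C)C)/C(=C(/COCc3ccc(OC)cc3)CO[Si](C)(C)C(C)(C)C)[C@@H](OCc3ccc(OC)cc3)[C@@]1([O-])C(CO[Si](CC)(CC)CC)=C[C@@H](O[Si](C)(C)C(C)(C)C)[C@H]2O[Si](CC)(CC)CC | intermediate
35 | (1(10)Z,4Z,2R,3S,6S,8R)-cyclodeca-1(10),4-dien-9-one: 2-OTBS, 3-OTES, 4-Me, 6-OTBS, 8-OPMB, 14-OTES, 7(11)-ene with C12H2OTBS cis to C6 and C13H2OPMB cis to C8 | COc1ccc(cc1)COC\C(CO[Si](C)(C)C(C)(C)C)=C1/[C@@H](OCc2ccc(OC)cc2)C(=O)/C(CO[Si](CC)(CC)CC)=C\[C@@H](O[Si](C)(C)C(C)(C)C)[C@@H](O[Si](CC)(CC)CC)/C(C)=C\[C@@H]1O[Si](C)(C)C(C)(C)C | intermediate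
36 | (9R)-alcohol from 35 (2R,3S,6S,8R,9R) | COc1ccc(cc1)COC\C(CO[Si](C)(C)C(C)(C)C)=C1/[C@@H](OCc2ccc(OC)cc2)[C@H](O)/C(CO[Si](CC)(CC)CC)=C\[C@@H](O[Si](C)(C)C(C)(C)C)[C@@H](O[Si](CC)(CC)CC)/C(C)=C\[C@@H]1O[Si](C)(C)C(C)(C)C | intermediate
37 | methyl (S)-2-methyloxirane-2-carboxylate | COC(=O)[C@]1(C)CO1 | starting material
38 | potassium (S)-2-methyloxirane-2-carboxylate | [K+].[O-]C(=O)[C@]1(C)CO1 | intermediate
39 | (S)-2-methyloxirane-2-carboxylic 2,4,6-trichlorobenzoic anhydride | O=C(OC(=O)[C@]1(C)CO1)c1c(Cl)cc(Cl)cc1Cl | intermediate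
40 | 9-O-[(S)-2-methyloxirane-2-carbonyl] derivative of 36 | COc1ccc(cc1)COC\C(CO[Si](C)(C)C(C)(C)C)=C1/[C@@H](OCc2ccc(OC)cc2)[C@H](OC(=O)[C@]3(C)CO3)/C(CO[Si](CC)(CC)CC)=C\[C@@H](O[Si](C)(C)C(C)(C)C)[C@@H](O[Si](CC)(CC)CC)/C(C)=C\[C@@H]1O[Si](C)(C)C(C)(C)C | intermediate
41 | 3,14-diol from 40 | COc1ccc(cc1)COC\C(CO[Si](C)(C)C(C)(C)C)=C1/[C@@H](OCc2ccc(OC)cc2)[C@H](OC(=O)[C@]3(C)CO3)/C(CO)=C\[C@@H](O[Si](C)(C)C(C)(C)C)[C@@H](O)/C(C)=C\[C@@H]1O[Si](C)(C)C(C)(C)C | intermediate
42 | 14-O-(3-methylbut-2-enoyl) derivative of 41 (3-OH free) | COc1ccc(cc1)COC\C(CO[Si](C)(C)C(C)(C)C)=C1/[C@@H](OCc2ccc(OC)cc2)[C@H](OC(=O)[C@]3(C)CO3)/C(COC(=O)C=C(C)C)=C\[C@@H](O[Si](C)(C)C(C)(C)C)[C@@H](O)/C(C)=C\[C@@H]1O[Si](C)(C)C(C)(C)C | intermediate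
43 | 3-methanesulfonate of 42 | COc1ccc(cc1)COC\C(CO[Si](C)(C)C(C)(C)C)=C1/[C@@H](OCc2ccc(OC)cc2)[C@H](OC(=O)[C@]3(C)CO3)/C(COC(=O)C=C(C)C)=C\[C@@H](O[Si](C)(C)C(C)(C)C)[C@@H](OS(C)(=O)=O)/C(C)=C\[C@@H]1O[Si](C)(C)C(C)(C)C | intermediate
44 | (2R,3R)-2,3-epoxide with free 6-OH and 12-OH (8-OPMB, 13-OPMB, both esters in place) | COc1ccc(cc1)COC\C(CO)=C1/[C@@H](OCc2ccc(OC)cc2)[C@H](OC(=O)[C@]3(C)CO3)/C(COC(=O)C=C(C)C)=C\[C@H]4O[C@@H]4/C(C)=C\[C@@H]1O | intermediate
45 | lactol (12-hydroxy-6,12-epoxy; either configuration at C12) from 44 | COc1ccc(cc1)COCC1=C2[C@@H](OCc3ccc(OC)cc3)[C@H](OC(=O)[C@]3(C)CO3)/C(COC(=O)C=C(C)C)=C\[C@H]4O[C@@H]4/C(C)=C\[C@@H]2OC1O | intermediate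
46 | butenolide (6,12-olide) with Z C4=C5, 2,3-epoxide, 8-OPMB, 13-OPMB | COc1ccc(cc1)COCC1=C2[C@@H](OCc3ccc(OC)cc3)[C@H](OC(=O)[C@]3(C)CO3)/C(COC(=O)C=C(C)C)=C\[C@H]4O[C@@H]4/C(C)=C\[C@@H]2OC1=O | intermediate
47 | (4S,5S)-4,5-epoxide of 46 (8,13-bis-PMB ether of the target diol) | COc1ccc(cc1)COCC1=C2[C@@H](OCc3ccc(OC)cc3)[C@H](OC(=O)[C@]3(C)CO3)/C(COC(=O)C=C(C)C)=C\[C@H]3O[C@@H]3[C@@]3(C)O[C@H]3[C@@H]2OC1=O | intermediate
48 | 8,13-diol (target without its two acetyl groups) | OCC1=C2[C@@H](O)[C@H](OC(=O)[C@]3(C)CO3)/C(COC(=O)C=C(C)C)=C\[C@H]3O[C@@H]3[C@@]3(C)O[C@H]3[C@@H]2OC1=O | intermediate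
49 | CNP0279449.1 (2R,3S,4S,5S,6R,8R,9R; ester 2S; 1(10)Z) | CC(=O)OCC1=C2[C@@H](OC(C)=O)[C@H](OC(=O)[C@]3(C)CO3)/C(COC(=O)C=C(C)C)=C\[C@H]3O[C@@H]3[C@@]3(C)O[C@H]3[C@@H]2OC1=O | target

## Step count and least certain steps

Total step count: 32. Longest linear sequence: 30 steps (steps 1–13, 15–22 and 24–32, from 1); steps 14 and 23 are branch steps.

**Step 21 (key).** The chair of ring A that puts the mesylate antiperiplanar to C4–C9 has a 1,3-diaxial contact between C3 and the C8 ether and allylic strain between the equatorial C6 silyloxy group and the alkylidene arm. Fragmentation may therefore be slow enough to be outrun by silyl transfer from O14 to the C9 alkoxide, or be followed by base-induced epimerisation at C8 of the product. The fallback replaces the sulfonate fragmentation by a retro-aldol cleavage of the same bond. It sets out from 29, whose peroxide is reduced with thiourea to the 6α,12-diol 5-ketone F1, and both hydroxyls are silylated to the bis-TBS 5-ketone F2. Treating F2 with KN(SiMe3)2 in the presence of the pyridyl triflimide of step 13 should make the C9 alkoxide cleave C4–C9 (the C5 ketone is the electron sink) and trap the C5 enolate of the ten-membered ring as the enol triflate F3. Reduction of the triflate with Pd(OAc)2, PPh3, HCO2H and Bu3N returns to the route at 35.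

**Step 4.** Facial discrimination by the remote ester may be poor, and BF3 may also bind the ester and erode the regiocontrol. The fallback gives up auxiliary control for a resolution. From 1, acetic anhydride gives the dienal acetate F4, Luche reduction the dienol acetate F5 and acetylation the diacetate diene F6. Cycloaddition of F6 with 7 under the conditions of step 4 gives the racemic adduct, which is resolved by preparative chromatography on a chiral phase to the adduct F7. The conditions of steps 5 to 7 then give the silyl dienol ether F8, the 9α-silyloxy ketone F9, the ketol F10, the 8β,9α-diol F11 and the PMB ether F12. Methanolysis as in step 8 removes both acetates and returns to the route at 14.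

**Step 13.** Sulfonylation may occur at O5 instead of O7, or excess thiolate may attack the product triflate. The fallback places the carbon at C7 by a 1,2-addition and an allylic transposition. It sets out from 20: reduction of the C5 carbonyl with i-Bu2AlH gives the 5-hydroxy enol ether F13 (not isolated), which on mild acid (oxalic acid, wet silica) collapses in the Stork–Danheiser sense to the 5-en-7-one F14. Addition of 26 in the presence of CeCl3 from the α face gives the 7β-tertiary alcohol F15. A 1,3-transposition catalysed by O3ReOSiPh3 moves the hydroxyl suprafacially to C5 and gives the 5β-hydroxy diene F16. Singlet-oxygen cycloaddition to F16 (in the presence of methanol to suppress hydroxyl-directed attack) returns to the route at 30.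

**Step 22.** The face of the ketone that is open to hydride depends on the conformation of the ten-membered ring, so the 9-epimer may dominate. The fallback uses inversion instead of retention at the esterification. The 9-epi-alcohol F17 is coupled with the free acid F18 (from 38 by careful acidification) under Mitsunobu conditions (PPh3, diisopropyl azodicarboxylate), which returns to the route at 40.

**Step 30.** The peracid may prefer the other face of C4=C5 or attack C1=C10. The fallback reaches the epoxide by two inversions instead of one suprafacial delivery. From 46, N-bromosuccinimide in wet THF forms the bromonium ion on the face the peracid prefers, and water opens it at the tertiary C4 from the opposite face to give the bromohydrin F19. Ag2O then closes the C4 oxygen onto C5 with inversion, which returns to the route at 47 with the epoxide on the face opposite to the first attack.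

## Further compounds

F1 | step 21 | 6α,12-diol 5-ketone (9α-OH; from 29) | C[C@]12C(=O)[C@H](O)/C(=C(/COCc3ccc(OC)cc3)CO)[C@@H](OCc3ccc(OC)cc3)[C@@]1(O)C(CO[Si](CC)(CC)CC)=C[C@@H](O[Si](C)(C)C(C)(C)C)[C@H]2O[Si](CC)(CC)CC
F2 | step 21 | 6,12-bis-TBS 5-ketone | C[C@]12C(=O)[C@H](O[Si](C)(C)C(C)(C)C)/C(=C(/COCc3ccc(OC)cc3)CO[Si](C)(C)C(C)(C)C)[C@@H](OCc3ccc(OC)cc3)[C@@]1(O)C(CO[Si](CC)(CC)CC)=C[C@@H](O[Si](C)(C)C(C)(C)C)[C@H]2O[Si](CC)(CC)CC
F3 | step 21 | ten-membered 9-ketone 5-enol triflate (C3 cis to C6 on C4=C5) | COc1ccc(cc1)COC\C(CO[Si](C)(C)C(C)(C)C)=C1/[C@@H](OCc2ccc(OC)cc2)C(=O)/C(CO[Si](CC)(CC)CC)=C\[C@@H](O[Si](C)(C)C(C)(C)C)[C@@H](O[Si](CC)(CC)CC)/C(C)=C(OS(=O)(=O)C(F)(F)F)\[C@@H]1O[Si](C)(C)C(C)(C)C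
F4 | step 4 | (1E,3E)-5-oxopenta-1,3-dien-1-yl acetate | CC(=O)O/C=C/C=C/C=O
F5 | step 4 | (1E,3E)-5-hydroxypenta-1,3-dien-1-yl acetate | CC(=O)O/C=C/C=C/CO
F6 | step 4 | (1E,3E)-penta-1,3-diene-1,5-diyl diacetate | CC(=O)O/C=C/C=C/COC(C)=O
F7 | step 4 | 3β-acetoxy analogue of 8 (resolved enantiomer) | C[C@]12C(=O)C=C(OC)C(=O)[C@H]1[C@@H](COC(C)=O)C=C[C@H]2OC(C)=O
F8 | step 4 | silyl dienol ether of F7 | C[C@]12C(=O)C=C(OC)C(O[Si](C)(C)C)=C1[C@@H](COC(C)=O)C=C[C@H]2OC(C)=O
F9 | step 4 | 9α-trimethylsilyloxy derivative of F7 | C[C@]12C(=O)C=C(OC)C(=O)[C@@]1(O[Si](C)(C)C)[C@@H](COC(C)=O)C=C[C@H]2OC(C)=O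
F10 | step 4 | 9α-hydroxy derivative of F7 | C[C@]12C(=O)C=C(OC)C(=O)[C@@]1(O)[C@@H](COC(C)=O)C=C[C@H]2OC(C)=O
F11 | step 4 | 8β,9α-diol in the acetate series | C[C@]12C(=O)C=C(OC)[C@@H](O)[C@@]1(O)[C@@H](COC(C)=O)C=C[C@H]2OC(C)=O
F12 | step 4 | 8β-PMB ether in the acetate series | C[C@]12C(=O)C=C(OC)[C@@H](OCc3ccc(OC)cc3)[C@@]1(O)[C@@H](COC(C)=O)C=C[C@H]2OC(C)=O
F13 | step 13 | 5-hydroxy-7-methoxy-6-ene (reduction product of 20) | C[C@]12[C@@H](O)C=C(OC)[C@@H](OCc3ccc(OC)cc3)[C@@]1(O)C(CO[Si](CC)(CC)CC)=C[C@@H](O[Si](C)(C)C(C)(C)C)[C@H]2O[Si](CC)(CC)CC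
F14 | step 13 | 5-en-7-one | C[C@]12C=CC(=O)[C@@H](OCc3ccc(OC)cc3)[C@@]1(O)C(CO[Si](CC)(CC)CC)=C[C@@H](O[Si](C)(C)C(C)(C)C)[C@H]2O[Si](CC)(CC)CC
F15 | step 13 | 7β-hydroxy-7-{3-[(4-methoxybenzyl)oxy]prop-1-en-2-yl}-5-ene | C[C@]12C=C[C@](O)(C(=C)COCc3ccc(OC)cc3)[C@@H](OCc3ccc(OC)cc3)[C@@]1(O)C(CO[Si](CC)(CC)CC)=C[C@@H](O[Si](C)(C)C(C)(C)C)[C@H]2O[Si](CC)(CC)CC
F16 | step 13 | 5β-hydroxy-6,11(12)-diene | C[C@]12[C@@H](O)C=C(C(=C)COCc3ccc(OC)cc3)[C@@H](OCc3ccc(OC)cc3)[C@@]1(O)C(CO[Si](CC)(CC)CC)=C[C@@H](O[Si](C)(C)C(C)(C)C)[C@H]2O[Si](CC)(CC)CC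
F17 | step 22 | 9-epi-alcohol (9S) | COc1ccc(cc1)COC\C(CO[Si](C)(C)C(C)(C)C)=C1/[C@@H](OCc2ccc(OC)cc2)[C@@H](O)/C(CO[Si](CC)(CC)CC)=C\[C@@H](O[Si](C)(C)C(C)(C)C)[C@@H](O[Si](CC)(CC)CC)/C(C)=C\[C@@H]1O[Si](C)(C)C(C)(C)C
F18 | step 22 | (S)-2-methyloxirane-2-carboxylic acid | OC(=O)[C@]1(C)CO1
F19 | step 30 | 4-hydroxy-5-bromo bromohydrin of 46 | COc1ccc(cc1)COCC1=C2[C@@H](OCc3ccc(OC)cc3)[C@H](OC(=O)[C@]3(C)CO3)/C(COC(=O)C=C(C)C)=C\[C@H]3O[C@@H]3[C@@](C)(O)[C@H](Br)[C@@H]2OC1=O
A1 | alternative 1 | seco aldoxime–allene | C=C=C[C@H]3O[C@@H]3[C@@]3(C)O[C@H]3[C@@H]2OC(=O)C(COC(C)=O)=C2[C@@H](OC(C)=O)/C=N/O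
A2 | alternative 1 | isoxazoline-bridged ten-membered ring | CC(=O)OCC1=C2[C@@H](OC(C)=O)C3=NOC/C3=C/[C@H]4O[C@@H]4[C@@]4(C)O[C@H]4[C@@H]2OC1=O
A3 | alternative 2 | seco glycidic acid–Z-vinyl bromide | OC(=O)[C@H]3O[C@@H]3[C@@]3(C)O[C@H]3[C@@H]2OC(=O)C(COC(C)=O)=C2[C@@H](OC(C)=O)[C@H](O[Si](C)(C)C(C)(C)C)/C(CO[Si](C)(C)C(C)(C)C)=C\Br
A4 | alternative 2 | target core with C9 and C14 silyl ethers | CC(=O)OCC1=C2[C@@H](OC(C)=O)[C@H](O[Si](C)(C)C(C)(C)C)/C(CO[Si](C)(C)C(C)(C)C)=C\[C@H]3O[C@@H]3[C@@]3(C)O[C@H]3[C@@H]2OC1=O
A5 | alternative 3 | seco C8,C9-dialdehyde | O=C/C(COC(=O)C=C(C)C)=C\[C@@H](O[Si](C)(C)C(C)(C)C)[C@@H](O[Si](CC)(CC)CC)[C@@]1(C)O[C@H]1[C@H](O[Si](C)(C)C(C)(C)C)/C(C=O)=C(/COC(C)=O)CO[Si](C)(C)C(C)(C)C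
A6 | alternative 3 | ten-membered C8,C9-syn-diol | CC(=O)OC\C(CO[Si](C)(C)C(C)(C)C)=C1/[C@@H](O)[C@H](O)/C(COC(=O)C=C(C)C)=C\[C@@H](O[Si](C)(C)C(C)(C)C)[C@@H](O[Si](CC)(CC)CC)[C@@]2(C)O[C@H]2[C@@H]1O[Si](C)(C)C(C)(C)C
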